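To judge how slow these two flasks are, I look for the concentration that their rate follows before I reckon anything.

- amber: starting material 0.050 M; partner 0.0475 M (fed, over 12 h); free catalyst 0.50 mM; temperature 40 °C; time 12 h
- grey: starting material 0.050 M; partner 0.0475 M (fed, over 12 h); free catalyst 0.50 mM; temperature 25 °C; time 12 h

    free catalyst + target ⇌ idle complex (K1 = 250 M⁻¹, k1 = 0.00685 M⁻¹ s⁻¹, Ea1 = 49.0 kJ mol⁻¹, ΔH1 = −55.0 kJ mol⁻¹)
    catalyst intermediate D → free catalyst + target (k2 = 0.0216 s⁻¹, Ea2 = 72.0 kJ mol⁻¹)
    catalyst intermediate C ⇌ catalyst intermediate D (K3 = 1.4, k3 = 0.00368 s⁻¹, Ea3 = 83.0 kJ mol⁻¹, ΔH3 = −21.0 kJ mol⁻¹)
    starting material + catalyst intermediate B → catalyst intermediate C (k4 = 0.105 M⁻¹ s⁻¹, Ea4 = 48.0 kJ mol⁻¹)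
    catalyst intermediate A → catalyst intermediate B (k5 = 0.00247 s⁻¹, Ea5 = 87.0 kJ mol⁻¹)
    partner + free catalyst ⇌ catalyst intermediate A (K6 = 5.53 M⁻¹, k6 = 0.0657 M⁻¹ s⁻¹, Ea6 = 67.0 kJ mol⁻¹, ΔH6 = −1.00 kJ mol⁻¹)
    (constants at 25 °C)

1. the best flask by amount of target, in percent of the starting material charged; "all alike" if 1.5 percentage points covers them all (amber / grey / all alike)
2. amount of target at the end, in percent of the starting material charged, amber
3. amount of target at the end, in percent of the starting material charged, grey

- target is meant together with its idle complex
- at 25 °C the constants are as listed, elsewhere as the activation energies and enthalpies make them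

- Each round uses one partner and one starting material and gives one target, so partner used counts target made. Even the whole charge gives K·cB = 0.263 at the grey temperature, where K is the binding constant of partner to free catalyst and cB the charge; because this is below one, I take the rate as first order in partner.
- Catalyst intermediate A either falls back or goes on, and the share going on is s = kg/(kg + kf/K), with kf the forward binding constant and kg the constant of its onward step. This share is 17.2 % in grey.
- With the whole catalyst charge c counted as free, partner is used pseudo-first-order with constant kf·c·s, and I multiply that by the dosing time tf to get N. N is 0.244 in grey and 1.20 in amber, and this feed number, the number of partner lifetimes that fit into the dose, is what I carry.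
- My first way draws a triangle: I let partner rise steadily as if none of it were consumed, and on that assumption the share of the charge used is N times 0.5. As percent of starting material, that gives 11.6 % in grey and 56.8 % in amber.
- My second way balances feed against consumption, which gives the used share 1 − (1 − e^(−N))/N. That is 11.3 % of the charge in grey and 41.7 % in amber, or 10.7 % and 39.6 % of the starting material.
- The two ways nearly agree in grey, but in amber the triangle stands higher. The triangle is the one that cheats, because with N larger in amber it goes on counting partner that has already been consumed.
- Both ways count the whole catalyst as free, yet at my grey figure idle complex over free catalyst comes to 1.34 at equilibrium, so I take my figures to be on the high side. I commit to amber ahead because N is larger there.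
- The forecast says amber, with 24.5 % for amber and 6.8 % for grey, lower than my figures, and its ground is: “Warming to 40 °C speeds the high-barrier steps about four- to fivefold and weakens product binding”.
- The simulation gives amber as the better flask, with 25.3 % in amber and 7.45 % in grey. In amber, half of the turnover of catalyst intermediate A to catalyst intermediate B was done by 7.31 h, while partner rose from 40.1 % of its charge at 6.00 h to 73.2 % at 12.0 h, and free catalyst fell from 64.9 % to 40.2 % of the catalyst charge as idle complex grew from 18.9 % to 40.1 %. The mean of those two free readings, 52.6 %, multiplied into N, turns my balance for amber into 24.5 %, a figure of my own made after the result from amber's own readings, so it is no test of the balance.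
- For a neighbour flask like amber but kept at 65 °C, N is 11.8, and amber's free share carried over gives 79.7 % of the starting material as target. The simulation gives 79.6 %, with 16.0 % of the partner left.

Its constants are made up; the rest is arithmetic.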